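With the bicyclo[3.2.1]octane numbered from the allyl bridgehead (C1; C2 H2; C3 OMe; C4 ketone; C5 OMe bridgehead; C6 aryl; C7 methyl; C8 OAc bridge), C8–O is β to the C4 carbonyl across fully substituted C5, and C5–C8 is the one bond shared by the cyclopentane and the cyclohexanone. Cutting it leaves a cycloheptanone (ring C1–C7) whose C1 carries allyl and formyl. In the forward sense the C5 enolate reaches across that ring to the aldehyde, closing both rings and setting C5 and C8 together; the quench then sets C3. The precursor comes from an iridium-catalysed allylation (C6), ring-closing metathesis and a cuprate addition/allylation relay (C7, C1).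

Key step: step 10

Assumption: C3 and C5, the methoxy-bearing carbons beside the ring ketone, are epimerisable in 6 to 15; they are drawn in one configuration and may be carried as epimer mixtures, because step 10 erases C5 and sets C3.

Locants C1–C8 in the text are those defined above; systematic names carry their own locants.

Step 1
Reactants: 1 methyl (E)-3-(3,4-dimethoxyphenyl)prop-2-enoate
Product: 2 (E)-3-(3,4-dimethoxyphenyl)prop-2-en-1-ol
Conditions: iBu2AlH (2.3 equiv), CH2Cl2, −78 °C; aq. potassium sodium tartrate
Reagents that add atoms: none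
Why: 1,2-Reduction of an α,β-unsaturated ester with diisobutylaluminium hydride gives the allylic alcohol and leaves the E-alkene and the aryl ethers untouched.

Step 2
Reactants: 2 (E)-3-(3,4-dimethoxyphenyl)prop-2-en-1-ol
Product: 3 (E)-3-(3,4-dimethoxyphenyl)prop-2-en-1-yl methyl carbonate
Conditions: ClCO2Me, pyridine, CH2Cl2, 0 °C
Reagents that add atoms: methyl chloroformate, COC(=O)Cl
Why: O-Acylation of the primary allylic alcohol with a chloroformate gives the linear allylic carbonate that serves as the leaving group in the allylic substitution.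

Step 3
Reactants: 3 (E)-3-(3,4-dimethoxyphenyl)prop-2-en-1-yl methyl carbonate; 4 1,3-dimethoxypropan-2-one
Product: 6 (3R,4S)-4-(3,4-dimethoxyphenyl)-1,3-dimethoxyhex-5-en-2-one, via monovalent copper enolate 5 (not isolated)
Conditions: 4 (2 equiv), LiN(SiMe3)2, CuBr, THF, 0 °C; then 3, [Ir(cod)Cl]2 (2 mol%), (Sa,S,S)-L (4 mol%), rt; L = O,O′-(1,1′-binaphthalene-2,2′-diyl) N,N-bis(1-phenylethyl)phosphoramidite
Reagents that add atoms: none
Why: Asymmetric allylic alkylation (iridium-catalysed allylic substitution) of a linear cinnamyl carbonate with the enolate of an α-alkoxy ketone gives the branched product, the cyclometallated catalyst from [Ir(cod)Cl]2 and the (Sa,S,S)-phosphoramidite choosing the face of the allyl terminus and so fixing C6 as S (the mirror-image ligand is taken if the sense proves opposite), while the symmetric ketone leaves no regiochemical choice in the nucleophile.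

Step 4
Reactants: 6 (3R,4S)-4-(3,4-dimethoxyphenyl)-1,3-dimethoxyhex-5-en-2-one; 7 ethyl 2-(bromomethyl)prop-2-enoate
Product: 9 ethyl (4S,6R,7S)-7-(3,4-dimethoxyphenyl)-4,6-dimethoxy-2-methylidene-5-oxonon-8-enoate, via lithium enolate 8 (not isolated)
Conditions: LiN(iPr)2 (1.0 equiv), THF, −78 °C; then 7 (1.5 equiv), −78 °C; aq. NH4Cl at −78 °C
Reagents that add atoms: none
Why: Kinetic deprotonation at −78 °C takes the less hindered methoxymethyl CH2 and the lithium enolate is C-alkylated by the allylic bromide (enolate alkylation with a 2-(bromomethyl)acrylate), the cold quench preventing a follow-up Michael ring closure; the new C3 centre needs no control because step 10 resets it.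

Step 5
Reactants: 9 ethyl (4S,6R,7S)-7-(3,4-dimethoxyphenyl)-4,6-dimethoxy-2-methylidene-5-oxonon-8-enoate
Product: 10 ethyl (3S,4R,6S)-3-(3,4-dimethoxyphenyl)-4,6-dimethoxy-5-oxocyclohept-1-ene-1-carboxylate
Conditions: second-generation Grubbs catalyst (5 mol%), CH2Cl2 (5 mM), 40 °C
Reagents that add atoms: none
Why: Ring-closing metathesis of the vinyl group onto the 1,1-disubstituted acrylate olefin, a standard entry to cyclic α,β-unsaturated esters, closes the seven-membered ring (C1=C7) with loss of ethene and touches no stereocentre.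

Step 6
Reactants: 10 ethyl (3S,4R,6S)-3-(3,4-dimethoxyphenyl)-4,6-dimethoxy-5-oxocyclohept-1-ene-1-carboxylate
Product: 11 (2R,3S,7S)-3-(3,4-dimethoxyphenyl)-5-(hydroxymethyl)-2,7-dimethoxycyclohept-4-en-1-ol (both carbinol epimers)
Conditions: iBu2AlH (4.5 equiv), CH2Cl2, −78 to −20 °C; aq. potassium sodium tartrate
Reagents that add atoms: none
Why: Hydride reduction with excess diisobutylaluminium hydride takes the conjugated ester to the allylic alcohol and the ketone to the carbinol together, which avoids any chemoselectivity problem; the carbinol configuration at C4 is irrelevant because step 7 reoxidises it.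

Step 7
Reactants: 11 (2R,3S,7S)-3-(3,4-dimethoxyphenyl)-5-(hydroxymethyl)-2,7-dimethoxycyclohept-4-en-1-ol
Product: 12 (3S,4R,6S)-3-(3,4-dimethoxyphenyl)-4,6-dimethoxy-5-oxocyclohept-1-ene-1-carbaldehyde
Conditions: Dess–Martin periodinane (3 equiv), CH2Cl2, 0 °C to rt
Reagents that add atoms: none
Why: Dess–Martin oxidation converts the allylic primary alcohol into the enal and the secondary alcohol into the ketone under base-free conditions, so the C6–H, which is benzylic and γ to the enal, is not exchanged.

Step 8
Reactants: 12 (3S,4R,6S)-3-(3,4-dimethoxyphenyl)-4,6-dimethoxy-5-oxocyclohept-1-ene-1-carbaldehyde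
Product: 13 (2R,3S,4R,5E,7S)-3-(3,4-dimethoxyphenyl)-2,7-dimethoxy-4-methyl-5-[(trimethylsilyloxy)methylidene]cycloheptan-1-one
Conditions: Me2CuLi (from MeLi and CuI, 1.5 equiv), Me3SiCl (3 equiv), THF, −78 °C; Et3N, pH 7 buffer
Reagents that add atoms: lithium dimethylcuprate, [Li+].C[Cu-]C; chlorotrimethylsilane, C[Si](C)(C)Cl
Why: Me3SiCl-accelerated conjugate addition of the organocuprate to the enal puts the methyl group on C7 anti to the neighbouring C6 aryl group (C7 becomes R) and traps the aldehyde enolate at once as its silyl enol ether, so no basic enolate stays beside the ketone.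

Step 9
Reactants: 13 (2R,3S,4R,5E,7S)-3-(3,4-dimethoxyphenyl)-2,7-dimethoxy-4-methyl-5-[(trimethylsilyloxy)methylidene]cycloheptan-1-one; 14 methyl prop-2-en-1-yl carbonate
Product: 15 (1S,2R,3S,4R,6S)-3-(3,4-dimethoxyphenyl)-4,6-dimethoxy-2-methyl-5-oxo-1-(prop-2-en-1-yl)cycloheptane-1-carbaldehyde
Conditions: 14 (2 equiv), Pd2(dba)3·CHCl3 (2.5 mol%), 1,2-bis(diphenylphosphino)ethane (10 mol%), THF, 65 °C
Reagents that add atoms: none
Why: Tsuji–Trost allylation of a silyl enol ether with an allyl carbonate under neutral conditions, in which the methoxide set free on decarboxylation takes the silyl group and the enolate joins the π-allylpalladium unit at C1 on the face away from the adjacent C7 methyl (the usual anti relay of conjugate addition then enolate trapping), building the quaternary centre with formyl cis to methyl.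

Step 10
Reactants: 15 (1S,2R,3S,4R,6S)-3-(3,4-dimethoxyphenyl)-4,6-dimethoxy-2-methyl-5-oxo-1-(prop-2-en-1-yl)cycloheptane-1-carbaldehyde
Product: 18 (1S,3S,5S,6S,7R,8S)-6-(3,4-dimethoxyphenyl)-8-hydroxy-3,5-dimethoxy-7-methyl-1-(prop-2-en-1-yl)bicyclo[3.2.1]octan-4-one, via lithium aldolate 16 (not isolated), via dilithium enolate alkoxide 17 (not isolated)
Conditions: LiN(SiMe3)2 (1.1 equiv), THF, −78 to −30 °C; LiN(iPr)2 (2.5 equiv), −78 to 0 °C; AcOH, THF, −78 °C
Reagents that add atoms: none
Why: LiN(SiMe3)2 enolises the ketone reversibly, hexamethyldisilazane carrying the proton between C3 and C5, and since only the C5 enolate can reach the non-enolisable formyl group (C3 would have to close a four-membered ring) all material drains into C5–C8 bond formation, an intramolecular, here transannular, aldol addition of a keto aldehyde of the kind known to give bridged β-hydroxy ketones. That single bond closes the cyclopentane C1–C7–C6–C5–C8 in the 5-(enolexo)-exo-trig mode and the six-membered ring C1–C2–C3–C4–C5–C8 in the 6-(enolendo)-exo-trig mode. C5 is set by the tether, because the formyl group stands on the C1 face cis to the C7 methyl and can bond only to that face of the enolate, which turns the C6 aryl group endo. C8 is set by the lithium-bridged closed transition state, which keeps the aldehyde oxygen next to the enolate oxygen (hydroxyl syn to the C2–C4 bridge) and turns the small formyl hydrogen toward the exo C7 methyl, and the chelated aldolate 16 resists retro-aldol cleavage. C3, which no enolate-based closure can preserve, is set last: LiN(iPr)2 converts 16 into the C3=C4 enolate 17, the only one possible now that C5 is quaternary, and acetic acid protonates it kinetically on the exo face, the endo face being covered by the C6 aryl ring while the nearby C8 oxygen can relay the proton, so the methoxy group ends endo as in the target. The selectivities needed, C5 over C3 reactivity, closure beside the chelating oxygen and exo protonation, are thus secured by ring size, by lithium chelation and by the aryl shield.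

Step 11
Reactants: 18 (1S,3S,5S,6S,7R,8S)-6-(3,4-dimethoxyphenyl)-8-hydroxy-3,5-dimethoxy-7-methyl-1-(prop-2-en-1-yl)bicyclo[3.2.1]octan-4-one
Product: 19 (1S,3S,5S,6S,7R,8S)-6-(3,4-dimethoxyphenyl)-3,5-dimethoxy-7-methyl-4-oxo-1-(prop-2-en-1-yl)bicyclo[3.2.1]octan-8-yl acetate
Conditions: Ac2O, DMAP (cat.), pyridine, CH2Cl2, 0 °C to rt
Reagents that add atoms: acetic anhydride, CC(=O)OC(C)=O
Why: DMAP-catalysed acylation (nucleophilic catalysis) esterifies the hindered secondary C8 alcohol, and C3, the only enolisable centre left, should hold because any exchange returns the proton to the same exo face.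

Compound list

1 | methyl (E)-3-(3,4-dimethoxyphenyl)prop-2-enoate | COC(=O)/C=C/c1ccc(OC)c(OC)c1 | starting material
2 | (E)-3-(3,4-dimethoxyphenyl)prop-2-en-1-ol | OC/C=C/c1ccc(OC)c(OC)c1 | intermediate
3 | (E)-3-(3,4-dimethoxyphenyl)prop-2-en-1-yl methyl carbonate | COC(=O)OC/C=C/c1ccc(OC)c(OC)c1 | intermediate
4 | 1,3-dimethoxypropan-2-one (1,3-dimethoxyacetone) | COCC(=O)COC | starting material
5 | monovalent copper enolate of 4, (1,3-dimethoxyprop-1-en-2-yl)oxycopper | COC=C(COC)O[Cu] | intermediate (not isolated)
6 | (3R,4S)-4-(3,4-dimethoxyphenyl)-1,3-dimethoxyhex-5-en-2-one (its C3 epimer may accompany it) | C=C[C@@H](c1ccc(OC)c(OC)c1)[C@@H](OC)C(=O)COC | intermediate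
7 | ethyl 2-(bromomethyl)prop-2-enoate | C=C(CBr)C(=O)OCC | starting material
8 | lithium enolate of 6, lithium (3R,4S)-4-(3,4-dimethoxyphenyl)-1,3-dimethoxyhexa-1,5-dien-2-olate | C=C[C@@H](c1ccc(OC)c(OC)c1)[C@@H](OC)C([O-])=COC.[Li+] | intermediate (not isolated)
9 | ethyl (4S,6R,7S)-7-(3,4-dimethoxyphenyl)-4,6-dimethoxy-2-methylidene-5-oxonon-8-enoate | C=C[C@@H](c1ccc(OC)c(OC)c1)[C@@H](OC)C(=O)[C@@H](OC)CC(=C)C(=O)OCC | intermediate
10 | ethyl (3S,4R,6S)-3-(3,4-dimethoxyphenyl)-4,6-dimethoxy-5-oxocyclohept-1-ene-1-carboxylate | CCOC(=O)C1=C[C@@H](c2ccc(OC)c(OC)c2)[C@@H](OC)C(=O)[C@@H](OC)C1 | intermediate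
11 | (2R,3S,7S)-3-(3,4-dimethoxyphenyl)-5-(hydroxymethyl)-2,7-dimethoxycyclohept-4-en-1-ol, both C1 carbinol epimers | OCC1=C[C@@H](c2ccc(OC)c(OC)c2)[C@@H](OC)C(O)[C@@H](OC)C1 | intermediate
12 | (3S,4R,6S)-3-(3,4-dimethoxyphenyl)-4,6-dimethoxy-5-oxocyclohept-1-ene-1-carbaldehyde | O=CC1=C[C@@H](c2ccc(OC)c(OC)c2)[C@@H](OC)C(=O)[C@@H](OC)C1 | intermediate
13 | (2R,3S,4R,5E,7S)-3-(3,4-dimethoxyphenyl)-2,7-dimethoxy-4-methyl-5-[(trimethylsilyloxy)methylidene]cycloheptan-1-one (methyl trans to aryl; the enol ether geometry is immaterial) | C[Si](C)(C)O/C=C1\C[C@H](OC)C(=O)[C@H](OC)[C@H](c2ccc(OC)c(OC)c2)[C@H]1C | intermediate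
14 | methyl prop-2-en-1-yl carbonate (allyl methyl carbonate) | C=CCOC(=O)OC | starting material
15 | (1S,2R,3S,4R,6S)-3-(3,4-dimethoxyphenyl)-4,6-dimethoxy-2-methyl-5-oxo-1-(prop-2-en-1-yl)cycloheptane-1-carbaldehyde (formyl cis to methyl, trans to aryl) | C=CC[C@]1(C=O)C[C@H](OC)C(=O)[C@H](OC)[C@H](c2ccc(OC)c(OC)c2)[C@H]1C | intermediate
16 | lithium aldolate, the lithium C8 alkoxide of 18 (C3 epimers) | C=CC[C@]12CC(OC)C(=O)[C@](OC)([C@H](c3ccc(OC)c(OC)c3)[C@H]1C)[C@H]2[O-].[Li+] | intermediate (not isolated)
17 | dilithium enolate alkoxide, the C8 alkoxide and C3=C4 enolate of 18 | C=CC[C@]12CC(OC)=C([O-])[C@](OC)([C@H](c3ccc(OC)c(OC)c3)[C@H]1C)[C@H]2[O-].[Li+].[Li+] | intermediate (not isolated)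
18 | (1S,3S,5S,6S,7R,8S)-6-(3,4-dimethoxyphenyl)-8-hydroxy-3,5-dimethoxy-7-methyl-1-(prop-2-en-1-yl)bicyclo[3.2.1]octan-4-one, numbered from the allyl bridgehead (aryl endo, methyl exo, 3-OMe endo, OH syn to the C2–C4 bridge) | C=CC[C@]12C[C@H](OC)C(=O)[C@](OC)([C@H](c3ccc(OC)c(OC)c3)[C@H]1C)[C@H]2O | intermediate
19 | (1S,3S,5S,6S,7R,8S)-6-(3,4-dimethoxyphenyl)-3,5-dimethoxy-7-methyl-4-oxo-1-(prop-2-en-1-yl)bicyclo[3.2.1]octan-8-yl acetate, numbered from the allyl bridgehead | C=CC[C@]12C[C@H](OC)C(=O)[C@](OC)([C@H](c3ccc(OC)c(OC)c3)[C@H]1C)[C@H]2OC(C)=O | target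

Total step count: 11. Longest linear sequence: 11 steps (1 to 19); 4, 7 and 14 are purchased.

Steps most likely to fail

Step 10. The C3 enolate may drain too slowly into the C5 enolate, the amide base may add to the hindered aldehyde, or enolisation of the bicyclic ketone from its shielded endo C–H may stay incomplete, so that the quench leaves C3 unresolved. The fallback sets out from 15 and returns at 18. Soft enolisation with MgBr2·OEt2 and iPr2NEt in CH2Cl2 (0 °C to rt) runs the same transannular aldol reversibly, without a nucleophilic base, and holds the product as its magnesium chelate. The aldol is then expected as the C3-epimeric hydroxy ketone F1, alone or mixed with 18. Me3SiOTf and Et3N (CH2Cl2, 0 °C) convert this material, whatever its C3 configuration, into the C8 silyl ether and C3=C4 silyl enol ether F2. Bu4NF buffered with AcOH (THF, −78 °C) removes both silyl groups and protonates C3 on the exo face to give 18.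

Step 9. Facial selectivity at C1 may be poor, because the C6 aryl group is 1,3 to the reacting carbon on the face that the allyl group has to enter, and the silyl enol ether may be lost by protodesilylation before it couples. The fallback sets out from 12 and returns at 15. The cuprate addition is run without Me3SiCl and the enolate is quenched with allyl chloroformate to give the allyl enol carbonate F3. Decarboxylative asymmetric allylic alkylation with Pd2(dba)3·CHCl3 and N,N′-(cyclohexane-1,2-diyl)bis[2-(diphenylphosphino)benzamide] (the ligand enantiomer matched to the substrate) then forms the quaternary centre under catalyst control and gives 15.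

Step 3. Enantioselectivity or branched selectivity may erode with the unstabilised, doubly oxygenated enolate, and the product may be allylated a second time. The fallback sets out from 3 and returns at 6. The same [Ir(cod)Cl]2/L catalyst is used with a stabilised nucleophile, sodium dimethyl 2-methoxymalonate (from the malonate and NaH), to give the allylated methoxymalonate F4. Krapcho demethoxycarbonylation (LiCl, wet DMSO, 150 °C) gives the methoxy ester F5. MeNH(OMe)·HCl with iPrMgCl gives the Weinreb amide F6, and methoxymethyllithium (from Bu3SnCH2OMe and BuLi, THF, −78 °C) converts it into 6.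

Further compounds
F1 | step 10 | (1S,3R,5S,6S,7R,8S)-6-(3,4-dimethoxyphenyl)-8-hydroxy-3,5-dimethoxy-7-methyl-1-(prop-2-en-1-yl)bicyclo[3.2.1]octan-4-one, the C3 epimer of 18 | C=CC[C@]12C[C@@H](OC)C(=O)[C@](OC)([C@H](c3ccc(OC)c(OC)c3)[C@H]1C)[C@H]2O
F2 | step 10 | C8 trimethylsilyl ether and C3=C4 trimethylsilyl enol ether of 18 | C=CC[C@]12CC(OC)=C(O[Si](C)(C)C)[C@](OC)([C@H](c3ccc(OC)c(OC)c3)[C@H]1C)[C@H]2O[Si](C)(C)C
F3 | step 9 | allyl enol carbonate of the conjugate adduct, the prop-2-en-1-yl carbonate analogue of 13 | C=CCOC(=O)O/C=C1\C[C@H](OC)C(=O)[C@H](OC)[C@H](c2ccc(OC)c(OC)c2)[C@H]1C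
F4 | step 3 | dimethyl 2-[(1S)-1-(3,4-dimethoxyphenyl)prop-2-en-1-yl]-2-methoxypropanedioate | C=C[C@@H](c1ccc(OC)c(OC)c1)C(OC)(C(=O)OC)C(=O)OC
F5 | step 3 | methyl (3S)-3-(3,4-dimethoxyphenyl)-2-methoxypent-4-enoate, C2 epimers | C=C[C@@H](c1ccc(OC)c(OC)c1)C(OC)C(=O)OC
F6 | step 3 | (3S)-3-(3,4-dimethoxyphenyl)-N,2-dimethoxy-N-methylpent-4-enamide, C2 epimers | C=C[C@@H](c1ccc(OC)c(OC)c1)C(OC)C(=O)N(C)OC
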